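**Strategy.** The route rests on forming the C4a–C8a bond of ring A. Ring A carries oxygen at C5, C6, C7 and C8a, with C6–O para to C8a–O and hydrogen at C8. This pattern maps onto methyl semisquarate (C6, C7, C8, C8a) joined to a 1-methoxyalkenyl unit (C5, C4a). Heating 3-methoxy-4-(methoxymethoxy)-4-[(Z)-1-methoxyalkenyl]cyclobutenone 22, which already carries the fully protected C4–C3–C2 chain and ring B (C3 set, C2 epimeric), opens the four-membered ring to a dienylketene and closes ring A in one operation. Only the C8a phenol is left free. Mitsunobu inversion at C2 then closes ring C; oxidation at C4 and deprotection finish the synthesis.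

Key step: step 12

Remark: locants C2–C8a are those of the chroman-4-one target; the C4 carbinol carbon and the quaternary carbinol carbon of the cyclobutenone are carried as epimer mixtures because both become sp2 later. The CIP label at C3 changes with the neighbouring groups although its spatial arrangement stays as set in step 3.

Remark: the protecting groups are removed in a fixed order under mutually exclusive conditions: C2–O triethylsilyl (buffered HF·pyridine), C4–O tert-butyldimethylsilyl (Bu4NF), C6–O methoxymethyl (acidic methanol), then ring B benzyl together with the C5 methyl (BCl3).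

Step 1
Reactants: 1 3-hydroxy-4,5-dimethoxybenzaldehyde
Product: 2 3-(benzyloxy)-4,5-dimethoxybenzaldehyde
Conditions: BnBr, K2CO3, DMF, rt
Reagents that add atoms: benzyl bromide BrCc1ccccc1
Why: Williamson etherification of the single phenol with a primary benzylic halide under carbonate conditions that leave the aldehyde untouched.

Step 2
Reactants: 3 (R)-4-benzyloxazolidin-2-one; 4 methoxyacetyl chloride
Product: 6 (R)-4-benzyl-3-(2-methoxyacetyl)oxazolidin-2-one, via N-lithio oxazolidinone 5 (not isolated)
Conditions: n-BuLi, THF, −78 °C; then 4, −78 → 0 °C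
Reagents that add atoms: none
Why: N-acylation of the lithiated carbamate nitrogen by the acid chloride is the standard entry to Evans imides, is fast at −78 °C and does not touch the stereocentre of the auxiliary.

Step 3
Reactants: 6 (R)-4-benzyl-3-(2-methoxyacetyl)oxazolidin-2-one; 2 3-(benzyloxy)-4,5-dimethoxybenzaldehyde
Product: 8 (R)-4-benzyl-3-[(2R,3S)-3-[3-(benzyloxy)-4,5-dimethoxyphenyl]-3-hydroxy-2-methoxypropanoyl]oxazolidin-2-one, via dibutylboron Z-enolate 7 (not isolated)
Conditions: Bu2BOTf, Et3N, CH2Cl2, −78 → 0 °C; then 2, −78 → 0 °C; H2O2, MeOH, pH 7 buffer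
Reagents that add atoms: none
Why: Evans syn-aldol reaction in which the Z boron enolate reacts through a closed Zimmerman–Traxler chair on the face away from the benzyl group of the auxiliary, setting the methoxy carbon (later C3) R and the carbinol carbon (later C2) S in a 2,3-syn relationship.

Step 4
Reactants: 8 aldol adduct
Product: 9 (2R,3S)-3-[3-(benzyloxy)-4,5-dimethoxyphenyl]-3-hydroxy-N,2-dimethoxy-N-methylpropanamide
Conditions: MeNHOMe·HCl, AlMe3, CH2Cl2, −10 → 0 °C; aq. KNa tartrate
Reagents that add atoms: N,O-dimethylhydroxylamine hydrochloride CNOC.Cl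
Why: Weinreb transamidation by the aluminium amide, assisted by the free β-hydroxyl as its aluminium alkoxide, replaces the auxiliary at 0 °C without retro-aldol cleavage or epimerisation.

Step 5
Reactants: 9 Weinreb amide
Product: 10 (2R,3S)-3-[3-(benzyloxy)-4,5-dimethoxyphenyl]-N,2-dimethoxy-N-methyl-3-[(triethylsilyl)oxy]propanamide
Conditions: Et3SiCl, imidazole, DMF, 0 °C → rt
Reagents that add atoms: chlorotriethylsilane CC[Si](Cl)(CC)CC
Why: Silylation of the secondary benzylic alcohol with the silyl group that can later be removed selectively beside a tert-butyldimethylsilyl ether.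

Step 6
Reactants: 10 silylated Weinreb amide
Product: 11 (2R,3S)-3-[3-(benzyloxy)-4,5-dimethoxyphenyl]-2-methoxy-3-[(triethylsilyl)oxy]propanal
Conditions: iBu2AlH, THF, −78 °C; aq. KNa tartrate
Reagents that add atoms: none
Why: Hydride reduction of the Weinreb amide stops at the chelated tetrahedral intermediate, which gives the aldehyde only on work-up, and the low temperature protects the α-methoxy stereocentre.

Step 7
Reactants: 11 aldehyde; 12 chloroacetaldehyde dimethyl acetal
Product: 14 (4S,5S)-5-[3-(benzyloxy)-4,5-dimethoxyphenyl]-1,4-dimethoxy-5-[(triethylsilyl)oxy]pent-1-yn-3-ol (C3 epimers; pentynol C3 is the later C4), via lithium methoxyacetylide 13 (not isolated)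
Conditions: Et2NH, n-BuLi, THF, 0 °C; 12, 0 °C; then 11, −78 °C
Reagents that add atoms: none
Why: Threefold reaction of the chloroacetal with LiNEt2 (two eliminations and deprotonation) gives the alkoxyacetylide, which adds 1,2 to the aldehyde at −78 °C faster than the aldehyde can epimerise; the new carbinol centre need not be controlled because it is oxidised in step 16.

Step 8
Reactants: 14 propargylic alcohol
Product: 15 tert-butyl{[(4R,5S)-5-[3-(benzyloxy)-4,5-dimethoxyphenyl]-1,4-dimethoxy-5-[(triethylsilyl)oxy]pent-1-yn-3-yl]oxy}dimethylsilane (C3 epimers)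
Conditions: TBSCl, imidazole, DMAP (cat.), DMF, rt
Reagents that add atoms: tert-butyldimethylsilyl chloride CC(C)(C)[Si](C)(C)Cl
Why: Silylation under basic, non-electrophilic conditions protects the future C4 oxygen and leaves the acid-sensitive ynol ether intact.

Step 9
Reactants: 15 silylated ynol ether
Product: 16 tributyl[(1E,4S,5S)-5-[3-(benzyloxy)-4,5-dimethoxyphenyl]-3-[(tert-butyldimethylsilyl)oxy]-1,4-dimethoxy-5-[(triethylsilyl)oxy]pent-1-en-1-yl]stannane (C3 epimers)
Conditions: Bu3SnH, Pd(PPh3)4 (cat.), THF, 0 °C → rt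
Reagents that add atoms: tributyltin hydride CCCC[SnH](CCCC)CCCC
Why: Palladium-catalysed syn-hydrostannation of a 1-alkoxyalk-1-yne places tin on the oxygen-bearing carbon (polarisation of the ynol ether, reinforced by the bulky silyloxy branch at the other terminus) and hydrogen cis to it.

Step 10
Reactants: 17 dimethyl squarate
Product: 19 3-methoxycyclobut-3-ene-1,2-dione (methyl semisquarate), via 4-hydroxy-2,3-dimethoxycyclobut-2-enone 18 (not isolated)
Conditions: LiAlH(OtBu)3, THF, −20 °C; then conc. HCl, CH2Cl2, rt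
Reagents that add atoms: water O
Why: Mono-reduction of one vinylogous ester carbonyl followed by acid-induced ionisation of the carbinol to a methoxy-stabilised cyclobutenyl cation, which is hydrolysed with loss of methanol, is the established squarate-to-semisquarate conversion.

Step 11
Reactants: 16 vinylstannane; 19 methyl semisquarate
Product: 22 4-[(1Z,4S,5S)-5-[3-(benzyloxy)-4,5-dimethoxyphenyl]-3-[(tert-butyldimethylsilyl)oxy]-1,4-dimethoxy-5-[(triethylsilyl)oxy]pent-1-en-1-yl]-3-methoxy-4-(methoxymethoxy)cyclobut-2-en-1-one (epimers at the ring carbinol carbon and at C4), via vinyllithium 20 (not isolated), via lithium cyclobutenolate 21 (not isolated)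
Conditions: n-BuLi, THF, −78 °C; add to 19, THF, −78 °C; then MOMCl, DMPU, −78 → −20 °C
Reagents that add atoms: chloromethyl methyl ether COCCl
Why: Tin–lithium exchange with retention of alkene geometry gives an α-methoxyvinyllithium that adds 1,2 to the carbonyl flanked by the methoxy-bearing carbon (the other carbonyl is a deactivated vinylogous ester), and O-alkylation of the tertiary alkoxide with the reactive chloromethyl ether fixes the ring A substitution pattern.

Step 12
Reactants: 22 cyclobutenone
Product: 25 2-[(2R,3S)-3-[3-(benzyloxy)-4,5-dimethoxyphenyl]-1-[(tert-butyldimethylsilyl)oxy]-2-methoxy-3-[(triethylsilyl)oxy]propyl]-3,5-dimethoxy-4-(methoxymethoxy)phenol (C1 epimers of the propyl chain, the later C4), via dienylketene 23 (not isolated), via cyclohexa-2,4-dienone 24 (not isolated)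
Conditions: toluene (degassed, 0.01 M), 110 °C
Reagents that add atoms: none
Why: Thermal conrotatory 4π ring opening of the bond between the carbonyl carbon and the quaternary carbon, driven by release of ring strain, gives dienylketene 23 whose ketene carbon is the future C8a; a thermally allowed disrotatory 6π electrocyclisation then joins it to the alkene terminus (future C4a) to give cyclohexadienone 24, which enolises to the phenol. This is the Moore rearrangement, for which 4-alkenyl cyclobutenones bearing a 4-alkoxy or 4-silyloxy group are the closest precedent. Ring A is closed as a six-membered carbocycle by this pericyclic 6π closure, forming the single C4a–C8a bond, and aromatisation follows. No stereocentre is created: the sp3 carbon formed at C4a is lost on enolisation and the scrambled ring carbinol carbon becomes aromatic C6, so all diastereomers of 22 converge on the two C4 epimers of 25. The step needs torquoselectivity, secured by the methoxymethoxy donor, which rotates outward and places the alkenyl group next to the ketene, and it needs an accessible alkene terminus, secured by the Z geometry, which turns the side chain away from the forming bond. The chain carries no free hydroxyl that could trap the ketene, and the regiochemistry of step 11 dictates the outcome: C8a–OH free, C6–O as methoxymethyl ether, methoxy at C5 and C7, hydrogen at C8.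

Step 13
Reactants: 25 phenol
Product: 26 2-[(2R,3S)-3-[3-(benzyloxy)-4,5-dimethoxyphenyl]-1-[(tert-butyldimethylsilyl)oxy]-3-hydroxy-2-methoxypropyl]-3,5-dimethoxy-4-(methoxymethoxy)phenol (C1 epimers of the propyl chain)
Conditions: HF·pyridine, pyridine, THF, 0 °C
Reagents that add atoms: none
Why: Buffered fluoride cleaves the less hindered and intrinsically more labile triethylsilyl ether, while the hindered C4 tert-butyldimethylsilyl ether and the aryl acetal survive and the near-neutral medium avoids ionisation at the activated C4 position.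

Step 14
Reactants: 26 phenol with free C2 hydroxyl
Product: 27 tert-butyl{[(2R,3R)-2-[3-(benzyloxy)-4,5-dimethoxyphenyl]-3,5,7-trimethoxy-6-(methoxymethoxy)chroman-4-yl]oxy}dimethylsilane (C4 epimers)
Conditions: PPh3, DIAD, THF, 0 °C → rt
Reagents that add atoms: none
Why: Intramolecular Mitsunobu etherification in which the C8a phenoxide displaces the C2 alkoxyphosphonium group in a 6-exo-tet SN2 closure of ring C with inversion, turning C2 from S to R and giving the 2,3-trans arrangement; the only other carbinol oxygen (C4) is silylated and cannot be activated.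

Step 15
Reactants: 27 silylated flavan
Product: 28 (2R,3S)-2-[3-(benzyloxy)-4,5-dimethoxyphenyl]-3,5,7-trimethoxy-6-(methoxymethoxy)chroman-4-ol (C4 epimers; same spatial arrangement at C3 as in 27)
Conditions: Bu4NF, THF, rt
Reagents that add atoms: none
Why: Fluoride cleaves the remaining silyl ether under basic conditions in which C4 cannot ionise, and the acetal, benzyl and methyl ethers are inert to fluoride.

Step 16
Reactants: 28 flavan-4-ol
Product: 29 (2R,3R)-2-[3-(benzyloxy)-4,5-dimethoxyphenyl]-3,5,7-trimethoxy-6-(methoxymethoxy)chroman-4-one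
Conditions: Dess–Martin periodinane, NaHCO3, CH2Cl2, rt
Reagents that add atoms: none
Why: Dess–Martin oxidation converts both epimers of the benzylic secondary alcohol into one ketone under buffered, near-neutral conditions that neither epimerise C3 nor attack the fully etherified arenes.

Step 17
Reactants: 29 protected flavanonol
Product: 30 (2R,3R)-2-[3-(benzyloxy)-4,5-dimethoxyphenyl]-6-hydroxy-3,5,7-trimethoxychroman-4-one
Conditions: conc. HCl (cat.), MeOH, 40 °C
Reagents that add atoms: none
Why: Acid-catalysed acetal exchange removes the aryl methoxymethyl group while methanol captures the methoxymethyl cation, and the ketone, the benzyl ether and the thermodynamically preferred 2,3-trans arrangement are stable to these conditions.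

Step 18
Reactants: 30 6-hydroxy flavanonol
Product: 31 (2R,3R)-5,6-dihydroxy-2-(3-hydroxy-4,5-dimethoxyphenyl)-3,7-dimethoxychroman-4-one (CNP0075601.1)
Conditions: BCl3, C6HMe5, CH2Cl2, −78 → 0 °C; MeOH/H2O
Reagents that add atoms: none
Why: BCl3 held in a six-membered chelate between the C4 carbonyl and the peri C5 methoxy oxygen cleaves only that methyl ether by chloride attack on the methyl group, and at the same time removes the ring B benzyl ether with pentamethylbenzene capturing the benzyl cation; the C7 methoxy (a vinylogous ester oxygen), the C3 methoxy and the ring B methoxy groups are not activated below 0 °C.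

**Compound list**

1 | 3-hydroxy-4,5-dimethoxybenzaldehyde | COc1cc(C=O)cc(O)c1OC | starting material
2 | 3-(benzyloxy)-4,5-dimethoxybenzaldehyde | COc1cc(C=O)cc(OCc2ccccc2)c1OC | intermediate
3 | (R)-4-benzyloxazolidin-2-one | O=C1N[C@H](Cc2ccccc2)CO1 | starting material
4 | methoxyacetyl chloride | COCC(Cl)=O | starting material
5 | N-lithio-(R)-4-benzyloxazolidin-2-one (not isolated) | [Li]N1[C@H](Cc2ccccc2)COC1=O | intermediate
6 | (R)-4-benzyl-3-(2-methoxyacetyl)oxazolidin-2-one | COCC(=O)N1[C@H](Cc2ccccc2)COC1=O | intermediate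
7 | dibutylboron (Z)-enolate of 6 (not isolated) | CO/C=C(\OB(CCCC)CCCC)N1[C@H](Cc2ccccc2)COC1=O | intermediate
8 | (R)-4-benzyl-3-[(2R,3S)-3-[3-(benzyloxy)-4,5-dimethoxyphenyl]-3-hydroxy-2-methoxypropanoyl]oxazolidin-2-one | O=C1OC[C@@H](Cc2ccccc2)N1C(=O)[C@H](OC)[C@@H](O)c1cc(OCc2ccccc2)c(OC)c(OC)c1 | intermediate
9 | (2R,3S)-3-[3-(benzyloxy)-4,5-dimethoxyphenyl]-3-hydroxy-N,2-dimethoxy-N-methylpropanamide | CON(C)C(=O)[C@H](OC)[C@@H](O)c1cc(OCc2ccccc2)c(OC)c(OC)c1 | intermediate
10 | (2R,3S)-3-[3-(benzyloxy)-4,5-dimethoxyphenyl]-N,2-dimethoxy-N-methyl-3-[(triethylsilyl)oxy]propanamide | CON(C)C(=O)[C@H](OC)[C@@H](O[Si](CC)(CC)CC)c1cc(OCc2ccccc2)c(OC)c(OC)c1 | intermediate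
11 | (2R,3S)-3-[3-(benzyloxy)-4,5-dimethoxyphenyl]-2-methoxy-3-[(triethylsilyl)oxy]propanal | O=C[C@H](OC)[C@@H](O[Si](CC)(CC)CC)c1cc(OCc2ccccc2)c(OC)c(OC)c1 | intermediate
12 | chloroacetaldehyde dimethyl acetal (2-chloro-1,1-dimethoxyethane) | COC(CCl)OC | starting material
13 | lithium methoxyacetylide (not isolated) | [Li]C#COC | intermediate
14 | (4S,5S)-5-[3-(benzyloxy)-4,5-dimethoxyphenyl]-1,4-dimethoxy-5-[(triethylsilyl)oxy]pent-1-yn-3-ol, C3 epimers | COC#CC(O)[C@H](OC)[C@@H](O[Si](CC)(CC)CC)c1cc(OCc2ccccc2)c(OC)c(OC)c1 | intermediate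
15 | tert-butyl{[(4R,5S)-5-[3-(benzyloxy)-4,5-dimethoxyphenyl]-1,4-dimethoxy-5-[(triethylsilyl)oxy]pent-1-yn-3-yl]oxy}dimethylsilane, C3 epimers | COC#CC(O[Si](C)(C)C(C)(C)C)[C@H](OC)[C@@H](O[Si](CC)(CC)CC)c1cc(OCc2ccccc2)c(OC)c(OC)c1 | intermediate
16 | tributyl[(1E,4S,5S)-5-[3-(benzyloxy)-4,5-dimethoxyphenyl]-3-[(tert-butyldimethylsilyl)oxy]-1,4-dimethoxy-5-[(triethylsilyl)oxy]pent-1-en-1-yl]stannane, C3 epimers | CCCC[Sn](CCCC)(CCCC)/C(OC)=C/C(O[Si](C)(C)C(C)(C)C)[C@H](OC)[C@@H](O[Si](CC)(CC)CC)c1cc(OCc2ccccc2)c(OC)c(OC)c1 | intermediate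
17 | dimethyl squarate (3,4-dimethoxycyclobut-3-ene-1,2-dione) | COC1=C(OC)C(=O)C1=O | starting material
18 | 4-hydroxy-2,3-dimethoxycyclobut-2-en-1-one (not isolated) | COC1=C(OC)C(O)C1=O | intermediate
19 | 3-methoxycyclobut-3-ene-1,2-dione | COC1=CC(=O)C1=O | intermediate
20 | (Z)-1-methoxyalkenyllithium from 16, lithium in place of tin (not isolated) | [Li]/C(OC)=C/C(O[Si](C)(C)C(C)(C)C)[C@H](OC)[C@@H](O[Si](CC)(CC)CC)c1cc(OCc2ccccc2)c(OC)c(OC)c1 | intermediate
21 | lithium alkoxide of the 4-hydroxy-3-methoxy-4-alkenylcyclobut-2-en-1-one, side chain as in 22 (not isolated) | [Li]OC1(C(=O)C=C1OC)/C(OC)=C/C(O[Si](C)(C)C(C)(C)C)[C@H](OC)[C@@H](O[Si](CC)(CC)CC)c1cc(OCc2ccccc2)c(OC)c(OC)c1 | intermediate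
22 | 4-[(1Z,4S,5S)-5-[3-(benzyloxy)-4,5-dimethoxyphenyl]-3-[(tert-butyldimethylsilyl)oxy]-1,4-dimethoxy-5-[(triethylsilyl)oxy]pent-1-en-1-yl]-3-methoxy-4-(methoxymethoxy)cyclobut-2-en-1-one, epimers at the ring carbinol carbon and at C3 of the side chain | O=C1C=C(OC)C1(OCOC)/C(OC)=C/C(O[Si](C)(C)C(C)(C)C)[C@H](OC)[C@@H](O[Si](CC)(CC)CC)c1cc(OCc2ccccc2)c(OC)c(OC)c1 | intermediate
23 | dienylketene from ring opening of 22, alkenyl group cis to the ketene-bearing carbon (not isolated) | O=C=C/C(OC)=C(OCOC)\C(OC)=C\C(O[Si](C)(C)C(C)(C)C)[C@H](OC)[C@@H](O[Si](CC)(CC)CC)c1cc(OCc2ccccc2)c(OC)c(OC)c1 | intermediate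
24 | 3,5-dimethoxy-4-(methoxymethoxy)-6-(side chain)cyclohexa-2,4-dien-1-one, side chain as in 25 (not isolated) | O=C1C=C(OC)C(OCOC)=C(OC)C1C(O[Si](C)(C)C(C)(C)C)[C@H](OC)[C@@H](O[Si](CC)(CC)CC)c1cc(OCc2ccccc2)c(OC)c(OC)c1 | intermediate
25 | 2-[(2R,3S)-3-[3-(benzyloxy)-4,5-dimethoxyphenyl]-1-[(tert-butyldimethylsilyl)oxy]-2-methoxy-3-[(triethylsilyl)oxy]propyl]-3,5-dimethoxy-4-(methoxymethoxy)phenol, C1 epimers of the propyl chain | COCOc1c(OC)cc(O)c(C(O[Si](C)(C)C(C)(C)C)[C@H](OC)[C@@H](O[Si](CC)(CC)CC)c2cc(OCc3ccccc3)c(OC)c(OC)c2)c1OC | intermediate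
26 | 2-[(2R,3S)-3-[3-(benzyloxy)-4,5-dimethoxyphenyl]-1-[(tert-butyldimethylsilyl)oxy]-3-hydroxy-2-methoxypropyl]-3,5-dimethoxy-4-(methoxymethoxy)phenol, C1 epimers of the propyl chain | COCOc1c(OC)cc(O)c(C(O[Si](C)(C)C(C)(C)C)[C@H](OC)[C@@H](O)c2cc(OCc3ccccc3)c(OC)c(OC)c2)c1OC | intermediate
27 | tert-butyl{[(2R,3R)-2-[3-(benzyloxy)-4,5-dimethoxyphenyl]-3,5,7-trimethoxy-6-(methoxymethoxy)chroman-4-yl]oxy}dimethylsilane, C4 epimers | COc1cc2c(c(OC)c1OCOC)C(O[Si](C)(C)C(C)(C)C)[C@H](OC)[C@@H](c1cc(OCc3ccccc3)c(OC)c(OC)c1)O2 | intermediate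
28 | (2R,3S)-2-[3-(benzyloxy)-4,5-dimethoxyphenyl]-3,5,7-trimethoxy-6-(methoxymethoxy)chroman-4-ol, C4 epimers | COc1cc2c(c(OC)c1OCOC)C(O)[C@H](OC)[C@@H](c1cc(OCc3ccccc3)c(OC)c(OC)c1)O2 | intermediate
29 | (2R,3R)-2-[3-(benzyloxy)-4,5-dimethoxyphenyl]-3,5,7-trimethoxy-6-(methoxymethoxy)chroman-4-one | COc1cc2c(c(OC)c1OCOC)C(=O)[C@H](OC)[C@@H](c1cc(OCc3ccccc3)c(OC)c(OC)c1)O2 | intermediate
30 | (2R,3R)-2-[3-(benzyloxy)-4,5-dimethoxyphenyl]-6-hydroxy-3,5,7-trimethoxychroman-4-one | COc1cc2c(c(OC)c1O)C(=O)[C@H](OC)[C@@H](c1cc(OCc3ccccc3)c(OC)c(OC)c1)O2 | intermediate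
31 | (2R,3R)-5,6-dihydroxy-2-(3-hydroxy-4,5-dimethoxyphenyl)-3,7-dimethoxychroman-4-one | COc1cc2c(c(O)c1O)C(=O)[C@H](OC)[C@@H](c1cc(O)c(OC)c(OC)c1)O2 | target

**Step count and risk**

Total: 18 steps. Longest linear sequence: 16 steps (from 3 through steps 2–9 and 11–18 to 31); steps 1 and 10 are side branches.

Steps most likely to fail:

1. Step 12 (key step). At 110 °C the allylic C4 silyl ether next to the enol ether may ionise or eliminate, or the dienylketene may be diverted before it closes (dimerisation, capture by adventitious nucleophiles). Ring A would then not form cleanly on the fully elaborated substrate. The fallback sets out from 19 and 11 and returns at 25; it makes ring A first on a substrate without the side chain and joins it to the chain by aryllithium addition. Methyl vinyl ether is lithiated with t-BuLi in THF and added to 19 at −78 °C, and the alkoxide is trapped with MOMCl to give 3-methoxy-4-(methoxymethoxy)-4-(1-methoxyvinyl)cyclobut-2-en-1-one F1. Heating in toluene gives 3,5-dimethoxy-4-(methoxymethoxy)phenol F2 by the same ring expansion. NBS in CH2Cl2 at −78 °C brominates one of the two equivalent positions ortho to the hydroxyl to give 2-bromo-3,5-dimethoxy-4-(methoxymethoxy)phenol F3. Treatment with n-BuLi (2 equiv, THF, −78 °C) deprotonates the phenol and exchanges bromine for lithium, and addition to aldehyde 11 gives the C4 carbinol with free C8a phenol F4 (C4 epimers). TBSOTf with 2,6-lutidine silylates both hydroxyls to give the bis-silyl ether F5, and K2CO3 in MeOH at 0 °C cleaves only the aryl silyl ether to give 25.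

2. Step 11. O-alkylation of the hindered lithium alkoxide may be too slow at the temperature at which the alkoxide is stable. It would then fragment on warming or be recovered unprotected. The fallback sets out from 16 and 19 and returns at 22; it takes the protection out of the organolithium step. The addition is run as before but quenched with aqueous NH4Cl at −78 °C, and the tertiary carbinol 4-hydroxy-3-methoxy-4-[(1Z)-1-methoxyalkenyl]cyclobut-2-en-1-one F6 (side chain as in 22) is isolated. The neutral alcohol is then alkylated with MOMCl, iPr2NEt and catalytic Bu4NI in CH2Cl2 at 0 °C → rt to give 22.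

3. Step 14. The benzylic alkoxyphosphonium intermediate may form sluggishly next to the hindered phenol or ionise before displacement. This would erode the inversion at C2 or lead to elimination toward C3. The fallback sets out from 25 and returns at 27; it separates activation (with retention) from displacement (with inversion). Ac2O in pyridine gives the aryl acetate of 25 F7. HF·pyridine/pyridine removes the triethylsilyl group to give the C2 alcohol F8. MsCl and Et3N in CH2Cl2 at −30 °C give the C2 methanesulfonate F9. K2CO3 in MeOH at 0 °C cleaves the acetate, and the phenoxide displaces the methanesulfonate intramolecularly with inversion to give 27.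

**Further compounds**

F1 | step 12 | 3-methoxy-4-(methoxymethoxy)-4-(1-methoxyvinyl)cyclobut-2-en-1-one | O=C1C=C(OC)C1(OCOC)C(=C)OC
F2 | step 12 | 3,5-dimethoxy-4-(methoxymethoxy)phenol | COCOc1c(OC)cc(O)cc1OC
F3 | step 12 | 2-bromo-3,5-dimethoxy-4-(methoxymethoxy)phenol | COCOc1c(OC)cc(O)c(Br)c1OC
F4 | step 12 | 2-[3-[3-(benzyloxy)-4,5-dimethoxyphenyl]-1-hydroxy-2-methoxy-3-[(triethylsilyl)oxy]propyl]-3,5-dimethoxy-4-(methoxymethoxy)phenol, configuration at C2 and C3 as in 25, C4 epimers | COCOc1c(OC)cc(O)c(C(O)[C@H](OC)[C@@H](O[Si](CC)(CC)CC)c2cc(OCc3ccccc3)c(OC)c(OC)c2)c1OC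
F5 | step 12 | tert-butyldimethylsilyl ether of 25 at the C8a phenol (bis-silyl ether at C4–O and C8a–O), C4 epimers | COCOc1c(OC)cc(O[Si](C)(C)C(C)(C)C)c(C(O[Si](C)(C)C(C)(C)C)[C@H](OC)[C@@H](O[Si](CC)(CC)CC)c2cc(OCc3ccccc3)c(OC)c(OC)c2)c1OC
F6 | step 11 | 4-hydroxy-3-methoxy-4-[(1Z,4S,5S)-5-[3-(benzyloxy)-4,5-dimethoxyphenyl]-3-[(tert-butyldimethylsilyl)oxy]-1,4-dimethoxy-5-[(triethylsilyl)oxy]pent-1-en-1-yl]cyclobut-2-en-1-one, epimer mixture | O=C1C=C(OC)C1(O)/C(OC)=C/C(O[Si](C)(C)C(C)(C)C)[C@H](OC)[C@@H](O[Si](CC)(CC)CC)c1cc(OCc2ccccc2)c(OC)c(OC)c1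
F7 | step 14 | acetate of 25 at the C8a phenol, C4 epimers | COCOc1c(OC)cc(OC(C)=O)c(C(O[Si](C)(C)C(C)(C)C)[C@H](OC)[C@@H](O[Si](CC)(CC)CC)c2cc(OCc3ccccc3)c(OC)c(OC)c2)c1OC
F8 | step 14 | acetate of 26 at the C8a phenol (free C2 hydroxyl), C4 epimers | COCOc1c(OC)cc(OC(C)=O)c(C(O[Si](C)(C)C(C)(C)C)[C@H](OC)[C@@H](O)c2cc(OCc3ccccc3)c(OC)c(OC)c2)c1OC
F9 | step 14 | C2 methanesulfonate of F8, configuration at C2 and C3 as in 26, C4 epimers | COCOc1c(OC)cc(OC(C)=O)c(C(O[Si](C)(C)C(C)(C)C)[C@H](OC)[C@@H](OS(C)(=O)=O)c2cc(OCc3ccccc3)c(OC)c(OC)c2)c1OC
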